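## Retrosynthetic overview

1. The target comes from its penta-O-benzyl ether (hydrogenolysis), and the 3-hydroxyl of the lower unit from cis-selective hydride reduction of a flavan-3-one.
2. Key C–C disconnection: C4–C4a of the lower (epiafzelechin) unit. An α-oxo gold carbene, made from a terminal alkyne and an N-oxide, acts as an α-keto cation (enolonium equivalent) and is attacked by the arene ortho to the ether oxygen. The arene carbon and the ketone α-carbon are both normally nucleophilic. The interflavan carbon sits para to that oxygen and the two ortho positions are equivalent, so only the 4→6 constitution can form.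
3. The (S)-aryl propargyl ether comes from copper-catalysed asymmetric propargylic etherification of 2,6-bis(benzyloxy)-4-hydroxybenzaldehyde (Vilsmeier product of 3,5-bis(benzyloxy)phenol); its formyl carbon becomes C4 of the upper unit.
4. The upper 2,4-cis flavan comes from a chiral-acid-catalysed [4+2] cycloaddition of an ortho-quinone methide (from ortho-hydroxyalkylation of 3-(benzyloxy)phenol by that aldehyde) with 4-(benzyloxy)styrene.
5. Ring order: all benzene rings are bought; the pyran ring of the upper unit is closed first (step 5), the pyran ring of the lower unit last (step 6).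

Assumption: the ligand enantiomer named in step 3 is taken to give the configuration drawn; if a first run shows the opposite sense, the mirror-image ligand is used and nothing else changes. In step 5 a first run shows which acid-catalyst enantiomer gives the configuration drawn.

## Route

Step 1
Reactants: 1 4-(benzyloxy)benzaldehyde; 2 ethynylmagnesium bromide
Product: 4 rac-1-[4-(benzyloxy)phenyl]prop-2-yn-1-yl acetate, via bromomagnesium propargylic alkoxide 3 (not isolated)
Conditions: HC≡CMgBr (1.2 equiv), THF, 0 °C; then Ac2O (1.5 equiv), 0 °C to rt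
Reagents that add atoms: acetic anhydride CC(=O)OC(C)=O
Why: Grignard 1,2-addition of the acetylide to the aldehyde, then O-acylation of the magnesium alkoxide in the same flask, gives the racemic propargylic acetate; no stereocontrol is needed because step 3 is enantioconvergent.

Step 2
Reactants: 5 3,5-bis(benzyloxy)phenol
Product: 7 2,6-bis(benzyloxy)-4-hydroxybenzaldehyde, via aryl iminium chloride 6 (not isolated)
Conditions: POCl3 (1.2 equiv), DMF, 0 °C to rt; then H2O, 50 °C
Reagents that add atoms: N,N-dimethylformamide CN(C)C=O; water O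
Why: Vilsmeier–Haack formylation of the phloroglucinol-type ring goes mainly para to the free hydroxyl (between the two benzyloxy groups), as with 3,5-dimethoxyphenol, and the minor chelated ortho isomer is removed by crystallisation; the formyl carbon becomes C4 of the upper unit and the para oxygen becomes O1 of the lower unit.

Step 3
Reactants: 7 2,6-bis(benzyloxy)-4-hydroxybenzaldehyde; 4 rac-1-[4-(benzyloxy)phenyl]prop-2-yn-1-yl acetate
Product: 8 2,6-bis(benzyloxy)-4-{[(1S)-1-[4-(benzyloxy)phenyl]prop-2-yn-1-yl]oxy}benzaldehyde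
Conditions: (CuOTf)2·C6H6 (5 mol %), (R,R)-Ph-pybox (10 mol %), iPr2NEt (1.2 equiv), 4 (1.3 equiv), toluene, −10 °C
Reagents that add atoms: none
Why: Copper-catalysed asymmetric propargylic etherification of a terminal-alkyne propargylic ester: the chiral pybox–copper catalyst ionises the acetate and directs phenoxide attack to one face of the propargylic carbon (both enantiomers of 4 converge), setting the (S) centre that later becomes C2 of the lower unit.

Step 4
Reactants: 8 2,6-bis(benzyloxy)-4-{[(1S)-1-[4-(benzyloxy)phenyl]prop-2-yn-1-yl]oxy}benzaldehyde; 9 3-(benzyloxy)phenol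
Product: 11 [4-(benzyloxy)-2-hydroxyphenyl][2,6-bis(benzyloxy)-4-{[(1S)-1-[4-(benzyloxy)phenyl]prop-2-yn-1-yl]oxy}phenyl]methanol (both carbinol epimers), via bromomagnesium 3-(benzyloxy)phenoxide 10 (not isolated)
Conditions: 9, EtMgBr (1.0 equiv), Et2O, 0 °C; solvent changed to toluene; then 8, 25 °C; pH 7 buffer
Reagents that add atoms: none
Why: Casiraghi-type ortho-specific hydroxyalkylation: the magnesium phenoxide binds the aldehyde and delivers the ring carbon ortho to oxygen (the less hindered site, para to the benzyloxy group) through a six-membered chelate to give the 2-hydroxybenzhydrol; the new carbinol centre is uncontrolled and is erased in step 5.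

Step 5
Reactants: 11 [4-(benzyloxy)-2-hydroxyphenyl][2,6-bis(benzyloxy)-4-{[(1S)-1-[4-(benzyloxy)phenyl]prop-2-yn-1-yl]oxy}phenyl]methanol; 12 4-(benzyloxy)styrene
Product: 14 (2S,4S)-7-(benzyloxy)-2-[4-(benzyloxy)phenyl]-4-[2,6-bis(benzyloxy)-4-{[(1S)-1-[4-(benzyloxy)phenyl]prop-2-yn-1-yl]oxy}phenyl]-3,4-dihydro-2H-chromene, via ortho-quinone methide 13 (not isolated)
Conditions: 3,3'-bis(2,4,6-triisopropylphenyl)-1,1'-binaphthyl-2,2'-diyl N-triflylphosphoramide (5 mol %, enantiomer as required for the (2S,4S) product), 12 (3 equiv), 4 Å MS, CH2Cl2, −20 °C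
Reagents that add atoms: none
Why: Chiral Brønsted acid catalysed dehydration to the ortho-quinone methide and inverse-electron-demand oxa-[4+2] cycloaddition (hetero-Diels–Alder) with the electron-rich styrene inside the chiral ion pair: endo approach places the 2- and 4-aryl groups cis and the catalyst selects the face giving (2S,4S), while any minor enantiomer carried from step 3 is now a separable diastereomer.

Step 6
Reactants: 14 (2S,4S)-7-(benzyloxy)-2-[4-(benzyloxy)phenyl]-4-[2,6-bis(benzyloxy)-4-{[(1S)-1-[4-(benzyloxy)phenyl]prop-2-yn-1-yl]oxy}phenyl]-3,4-dihydro-2H-chromene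
Product: 16 (2R)-5,7-bis(benzyloxy)-2-[4-(benzyloxy)phenyl]-6-{(2S,4S)-7-(benzyloxy)-2-[4-(benzyloxy)phenyl]-3,4-dihydro-2H-chromen-4-yl}-2H-chromen-3(4H)-one, via α-oxo gold carbene 15 (not isolated)
Conditions: (Me4tBuXPhos)AuNTf2 (5 mol %), 2,6-dichloropyridine N-oxide (1.3 equiv), 1,2-dichloroethane, 25 °C
Reagents that add atoms: 2,6-dichloropyridine N-oxide [O-][n+]1c(Cl)cccc1Cl
Why: Gold-catalysed alkyne oxidation followed by intramolecular Friedel–Crafts-type carbene arylation: the N-oxide adds to the internal carbon of the gold-bound terminal alkyne and loss of 2,6-dichloropyridine leaves an α-oxo gold carbene, an α-keto cation (enolonium) equivalent whose carbon (the future C4, normally the nucleophilic enolate carbon of the ketone) is attacked by the electron-rich arene ortho to the ether oxygen in a six-membered closure; both ortho positions are equivalent and para to the interflavan carbon, so only the 6-linked chroman-3-one forms and the ether centre is carried over unchanged as (2R).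

Step 7
Reactants: 16 (2R)-5,7-bis(benzyloxy)-2-[4-(benzyloxy)phenyl]-6-{(2S,4S)-7-(benzyloxy)-2-[4-(benzyloxy)phenyl]-3,4-dihydro-2H-chromen-4-yl}-2H-chromen-3(4H)-one
Product: 17 (2R,3R)-5,7-bis(benzyloxy)-2-[4-(benzyloxy)phenyl]-6-{(2S,4S)-7-(benzyloxy)-2-[4-(benzyloxy)phenyl]-3,4-dihydro-2H-chromen-4-yl}-3,4-dihydro-2H-chromen-3-ol
Conditions: LiBH(s-Bu)3 (L-Selectride, 1.5 equiv), LiBr, THF, −78 °C; then H2O
Reagents that add atoms: none
Why: Diastereoselective ketone reduction with a bulky hydride, which attacks C3 from the face opposite the 2-aryl group and gives the axial 3-hydroxyl cis to the aryl (2R,3R), as in the known flavan-3-one to epi-series reduction.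

Step 8
Reactants: 17 (2R,3R)-5,7-bis(benzyloxy)-2-[4-(benzyloxy)phenyl]-6-{(2S,4S)-7-(benzyloxy)-2-[4-(benzyloxy)phenyl]-3,4-dihydro-2H-chromen-4-yl}-3,4-dihydro-2H-chromen-3-ol
Product: 18 (2R,3R)-6-[(2S,4S)-7-hydroxy-2-(4-hydroxyphenyl)-3,4-dihydro-2H-chromen-4-yl]-2-(4-hydroxyphenyl)-3,4-dihydro-2H-chromene-3,5,7-triol
Conditions: H2 (1 atm), Pd(OH)2/C, THF/MeOH 1:1, 25 °C
Reagents that add atoms: none
Why: Catalytic hydrogenolysis of the five benzyl ethers under mild conditions that leave the cyclic benzylic ethers, the interflavan bond and all four stereocentres untouched.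

## Compound list

1 | 4-(benzyloxy)benzaldehyde | O=Cc1ccc(OCc2ccccc2)cc1 | starting material
2 | ethynylmagnesium bromide (0.5 M in THF) | C#C[Mg]Br | starting material
3 | bromomagnesium 1-[4-(benzyloxy)phenyl]prop-2-yn-1-olate (racemic, formed in the flask in step 1) | C#CC(O[Mg]Br)c1ccc(OCc2ccccc2)cc1 | intermediate
4 | rac-1-[4-(benzyloxy)phenyl]prop-2-yn-1-yl acetate | C#CC(OC(C)=O)c1ccc(OCc2ccccc2)cc1 | intermediate
5 | 3,5-bis(benzyloxy)phenol | Oc1cc(OCc2ccccc2)cc(OCc2ccccc2)c1 | starting material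
6 | N-{[2,6-bis(benzyloxy)-4-hydroxyphenyl]methylidene}-N-methylmethanaminium chloride (formed in the flask in step 2) | C[N+](C)=Cc1c(OCc2ccccc2)cc(O)cc1OCc1ccccc1.[Cl-] | intermediate
7 | 2,6-bis(benzyloxy)-4-hydroxybenzaldehyde | O=Cc1c(OCc2ccccc2)cc(O)cc1OCc1ccccc1 | intermediate
8 | 2,6-bis(benzyloxy)-4-{[(1S)-1-[4-(benzyloxy)phenyl]prop-2-yn-1-yl]oxy}benzaldehyde | O=Cc1c(OCc2ccccc2)cc(O[C@@H](C#C)c2ccc(OCc3ccccc3)cc2)cc1OCc1ccccc1 | intermediate
9 | 3-(benzyloxy)phenol | Oc1cccc(OCc2ccccc2)c1 | starting material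
10 | bromomagnesium 3-(benzyloxy)phenoxide (formed in the flask in step 4) | Br[Mg]Oc1cccc(OCc2ccccc2)c1 | intermediate
11 | [4-(benzyloxy)-2-hydroxyphenyl][2,6-bis(benzyloxy)-4-{[(1S)-1-[4-(benzyloxy)phenyl]prop-2-yn-1-yl]oxy}phenyl]methanol (both carbinol epimers) | OC(c1ccc(OCc2ccccc2)cc1O)c1c(OCc2ccccc2)cc(O[C@@H](C#C)c2ccc(OCc3ccccc3)cc2)cc1OCc1ccccc1 | intermediate
12 | 4-(benzyloxy)styrene | C=Cc1ccc(OCc2ccccc2)cc1 | starting material
13 | (6E)-3-(benzyloxy)-6-{[2,6-bis(benzyloxy)-4-{[(1S)-1-[4-(benzyloxy)phenyl]prop-2-yn-1-yl]oxy}phenyl]methylidene}cyclohexa-2,4-dien-1-one (ortho-quinone methide, formed in the flask in step 5) | O=C1C=C(OCc2ccccc2)C=C/C1=C\c1c(OCc2ccccc2)cc(O[C@@H](C#C)c2ccc(OCc3ccccc3)cc2)cc1OCc1ccccc1 | intermediate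
14 | (2S,4S)-7-(benzyloxy)-2-[4-(benzyloxy)phenyl]-4-[2,6-bis(benzyloxy)-4-{[(1S)-1-[4-(benzyloxy)phenyl]prop-2-yn-1-yl]oxy}phenyl]-3,4-dihydro-2H-chromene (2,4-cis) | c1ccccc1COc1ccc([C@@H]2C[C@H](c3c(OCc5ccccc5)cc(O[C@@H](C#C)c4ccc(OCc5ccccc5)cc4)cc3OCc3ccccc3)c3ccc(OCc4ccccc4)cc3O2)cc1 | intermediate
15 | α-oxo gold carbene: {(3R)-3-[aryloxy]-3-[4-(benzyloxy)phenyl]-2-oxopropylidene}(Me4tBuXPhos)gold bis(trifluoromethanesulfonyl)imide, aryl being the 3,5-bis(benzyloxy)-4-[(2S,4S)-chroman-4-yl]phenyl group of 14; Me4tBuXPhos is di-tert-butyl(2',4',6'-triisopropyl-3,4,5,6-tetramethylbiphenyl-2-yl)phosphine (formed in the flask in step 6) | c1ccccc1COc1ccc([C@@H]2C[C@H](c3c(OCc5ccccc5)cc(O[C@@H](C(=O)C=[Au][P+](C(C)(C)C)(C(C)(C)C)c4c(C)c(C)c(C)c(C)c4-c4c(C(C)C)cc(C(C)C)cc4C(C)C)c4ccc(OCc5ccccc5)cc4)cc3OCc3ccccc3)c3ccc(OCc4ccccc4)cc3O2)cc1.[N-](S(=O)(=O)C(F)(F)F)S(=O)(=O)C(F)(F)F | intermediate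
16 | (2R)-5,7-bis(benzyloxy)-2-[4-(benzyloxy)phenyl]-6-{(2S,4S)-7-(benzyloxy)-2-[4-(benzyloxy)phenyl]-3,4-dihydro-2H-chromen-4-yl}-2H-chromen-3(4H)-one | c1ccccc1COc1ccc([C@@H]2C[C@H](c3c(OCc5ccccc5)cc4c(c3OCc3ccccc3)CC(=O)[C@@H](c3ccc(OCc5ccccc5)cc3)O4)c3ccc(OCc4ccccc4)cc3O2)cc1 | intermediate
17 | (2R,3R)-5,7-bis(benzyloxy)-2-[4-(benzyloxy)phenyl]-6-{(2S,4S)-7-(benzyloxy)-2-[4-(benzyloxy)phenyl]-3,4-dihydro-2H-chromen-4-yl}-3,4-dihydro-2H-chromen-3-ol | c1ccccc1COc1ccc([C@@H]2C[C@H](c3c(OCc5ccccc5)cc4c(c3OCc3ccccc3)C[C@@H](O)[C@@H](c3ccc(OCc5ccccc5)cc3)O4)c3ccc(OCc4ccccc4)cc3O2)cc1 | intermediate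
18 | (2R,3R)-6-[(2S,4S)-7-hydroxy-2-(4-hydroxyphenyl)-3,4-dihydro-2H-chromen-4-yl]-2-(4-hydroxyphenyl)-3,4-dihydro-2H-chromene-3,5,7-triol (CNP0167324.1) | Oc1ccc([C@@H]2C[C@H](c3c(O)cc4c(c3O)C[C@@H](O)[C@@H](c3ccc(O)cc3)O4)c3ccc(O)cc3O2)cc1 | target

## Step count and risks

Total step count: 8.
Longest linear sequence: 7 steps (steps 2 to 8, from 5 to 18); step 1 is a one-step side branch.

Steps most likely to fail:

Step 6 (gold oxidation and ring closure). The electron-rich ring may instead add directly to the gold-bound alkyne (6-endo hydroarylation to a 2H-chromene), the carbene may be oxidised a second time, or the doubly activated propargylic ether may ionise. The fallback keeps the α-keto cation logic but uses a classical α-halo ketone. It sets out from 14: the alkyne C–H is brominated (NBS, 10 mol % AgNO3, acetone, 25 °C) to the 1-bromoalkyne F1. Markovnikov hydration (Ph3PAuNTf2 2 mol %, H2O, 1,4-dioxane, 25 °C; no carbene is involved) gives the bromomethyl ketone F2. AgOTf with 2,6-di-tert-butyl-4-methylpyridine in CH2Cl2 at −20 °C then ionises the C–Br bond and the arene closes the ring ortho to the ether oxygen, which returns the route at 16.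

Step 5 (asymmetric [4+2]). The di-ortho-substituted aryl group on the methide carbon may erode facial control, and the strong chiral acid may attack the propargylic ether. The fallback gives up catalyst control and resolves through the centre already present. It sets out from 11: with achiral diphenyl phosphate (5 mol %, CH2Cl2, 0 °C) and 12, the endo preference still gives only 2,4-cis chromans, now as a roughly 1:1 pair of 14 and the (2R,4R)-diastereomer F3. Because the (S)-propargylic centre is fixed these two are diastereomers and are separated by chromatography or crystallisation; 14 re-enters the route.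

Step 4 (ortho-hydroxyalkylation). The hindered, electron-rich aldehyde 8 may react slowly, and the very ionisable product may add a second phenol to give a triarylmethane. The fallback templates the condensation on boron. It sets out from 8 and 9: PhB(OH)2 and catalytic propanoic acid in refluxing toluene (Dean–Stark) give the cyclic phenylboronate F4 (a 4H-1,3,2-benzodioxaborinine), which cannot ionise further and is isolable. Transesterification with propane-1,3-diol in THF at 25 °C releases the benzhydrol and returns the route at 11.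

Further compounds

F1 | step 6 | (2S,4S)-7-(benzyloxy)-2-[4-(benzyloxy)phenyl]-4-[2,6-bis(benzyloxy)-4-{[(1R)-1-[4-(benzyloxy)phenyl]-3-bromoprop-2-yn-1-yl]oxy}phenyl]-3,4-dihydro-2H-chromene | c1ccccc1COc1ccc([C@@H]2C[C@H](c3c(OCc5ccccc5)cc(O[C@@H](C#CBr)c4ccc(OCc5ccccc5)cc4)cc3OCc3ccccc3)c3ccc(OCc4ccccc4)cc3O2)cc1
F2 | step 6 | (2S,4S)-7-(benzyloxy)-2-[4-(benzyloxy)phenyl]-4-[2,6-bis(benzyloxy)-4-{[(1R)-1-[4-(benzyloxy)phenyl]-3-bromo-2-oxopropyl]oxy}phenyl]-3,4-dihydro-2H-chromene | c1ccccc1COc1ccc([C@@H]2C[C@H](c3c(OCc5ccccc5)cc(O[C@@H](C(=O)CBr)c4ccc(OCc5ccccc5)cc4)cc3OCc3ccccc3)c3ccc(OCc4ccccc4)cc3O2)cc1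
F3 | step 5 | (2R,4R)-7-(benzyloxy)-2-[4-(benzyloxy)phenyl]-4-[2,6-bis(benzyloxy)-4-{[(1S)-1-[4-(benzyloxy)phenyl]prop-2-yn-1-yl]oxy}phenyl]-3,4-dihydro-2H-chromene | c1ccccc1COc1ccc([C@H]2C[C@@H](c3c(OCc5ccccc5)cc(O[C@@H](C#C)c4ccc(OCc5ccccc5)cc4)cc3OCc3ccccc3)c3ccc(OCc4ccccc4)cc3O2)cc1
F4 | step 4 | 7-(benzyloxy)-4-[2,6-bis(benzyloxy)-4-{[(1S)-1-[4-(benzyloxy)phenyl]prop-2-yn-1-yl]oxy}phenyl]-2-phenyl-4H-1,3,2-benzodioxaborinine (both C4 epimers) | c1ccccc1B1OC(c2c(OCc3ccccc3)cc(O[C@@H](C#C)c3ccc(OCc4ccccc4)cc3)cc2OCc2ccccc2)c2ccc(OCc3ccccc3)cc2O1
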